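Ring E is made by an enantioselective Diels–Alder reaction, ring C by the lactone Ireland–Claisen contraction, ring D by metathesis, ring B by a Heck closure, and the dioxane by an o-quinone [4+2] addition that is flagged as a new method.

**Retrosynthetic overview**

- Last bonds: the cis-fused dioxane (C2–O–G5, C3–O–G1) by [4+2] addition of the ring A o-quinone to the G1=G5 bond of a 3-silyloxy guaia-1(5),3,11-triene made from (S)-carvone; G3=G4 then comes from the enol nonaflate.
- Ring B: C5–C6 by aryl Grignard addition and oxidation, C9–C10 by a 6-exo Heck reaction on C9=C11 (sets C9). Ring D: metathesis of vinyl groups on C14 and C17; both ring alkenes are then hydrogenated.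
- Ring C (key): the strategy rests on C14 (quaternary: methyl, C15) and C8 (H), adjacent in ring C (C8, C9, C11, C12, C13, C14) beside quaternary C13, with C11 three atoms from C14. A C15/C11 δ-lactone carrying the (E)-C9=C8 alkenyl group on C11 contracts by Ireland–Claisen rearrangement (new C8–C14 bond, alkene to C9=C11).
- The lactone comes from a C11 enone (alkenyllithium, then CBS reduction); C13 is set by an acyclic Ireland–Claisen rearrangement of a (Z)-allyl propanoate; ring E with C17 and C18 comes from an enantioselective Diels–Alder reaction.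
- Ring order: E, C, D, B (ring A is brought in as the arene), then the dioxane with the two guaiane rings.

Key step: step 20

Assumption: the target is taken exactly as its SMILES reads (friedelane numbering C1–C28 for the triterpenoid part, G1–G15 for the guaiane part; 8β-H cis to the C9 and C14 methyls, 18α-H trans to the C17 methyl, dioxane oxygens cis to each other and anti to the G10 methyl), and the oxazaborolidinium catalyst of step 4 is used as the enantiomer that exposes the C18 Si face of enal 4 (formyl C–H···O model).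

**Route**

Step 1
Reactants: 1 2,2-dimethoxyacetaldehyde; 2 ethyl 2-(triphenyl-λ5-phosphanylidene)propanoate
Product: 3 ethyl (E)-4,4-dimethoxy-2-methylbut-2-enoate
Conditions: CH2Cl2, rt
Reagents that add atoms: none
Why: Wittig olefination with a stabilised ylide should give the (E)-enoate, the ester trans to the acetal carbon.

Step 2
Reactants: 3 ethyl (E)-4,4-dimethoxy-2-methylbut-2-enoate
Product: 4 ethyl (E)-2-methyl-4-oxobut-2-enoate
Conditions: 1 M aq. HCl, acetone, rt
Reagents that add atoms: water, O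
Why: Acid-catalysed acetal hydrolysis should free the aldehyde without touching the conjugated ester or the (E) geometry.

Step 3
Reactants: 5 but-3-en-2-one
Product: 6 2-(triisopropylsilyloxy)buta-1,3-diene
Conditions: i-Pr3SiOSO2CF3, Et3N, Et2O, 0 °C → rt
Reagents that add atoms: triisopropylsilyl trifluoromethanesulfonate, CC(C)[Si](C(C)C)(C(C)C)OS(=O)(=O)C(F)(F)F
Why: Soft enolisation (O-silylation, then deprotonation by the amine) of the enone should give the 2-silyloxy diene.

Step 4
Reactants: 4 ethyl (E)-2-methyl-4-oxobut-2-enoate; 6 2-(triisopropylsilyloxy)buta-1,3-diene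
Product: 7 ethyl (1S,6S)-6-formyl-1-methyl-3-(triisopropylsilyloxy)cyclohex-3-ene-1-carboxylate
Conditions: 1-(2-methylphenyl)-3,3-diphenyltetrahydro-1H,3H-pyrrolo[1,2-c][1,3,2]oxazaborole (20 mol %; enantiomer chosen for the configuration of 7), HN(SO2CF3)2 (20 mol %), CH2Cl2, −78 → −40 °C
Reagents that add atoms: none
Why: Enantioselective Diels–Alder reaction of the formyl-bound oxazaborolidinium complex closes ring E by [4+2] addition; the nucleophilic diene terminus bonds to C17 (β to the formyl group), which places the silyloxy carbon at C21; the (E) dienophile geometry makes the formyl group trans to the ester (cis to the C17 methyl); the catalyst fixes the absolute sense at C17 and C18 by directing the diene to the C18 Si face.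

Step 5
Reactants: 7 ethyl (1S,6S)-6-formyl-1-methyl-3-(triisopropylsilyloxy)cyclohex-3-ene-1-carboxylate
Product: 8 ethyl 6-(2,2-dibromoethenyl)-1-methyl-3-(triisopropylsilyloxy)cyclohex-3-ene-1-carboxylate
Conditions: CBr4, PPh3, Zn dust, CH2Cl2, rt (ylide formed first); then 7, 0 °C
Reagents that add atoms: carbon tetrabromide, BrC(Br)(Br)Br
Why: Corey–Fuchs (Ramirez) dibromo-olefination runs under neutral conditions, so the epimerisable C18 and the silyl enol ether should survive.

Step 6
Reactants: 8 ethyl 6-(2,2-dibromoethenyl)-1-methyl-3-(triisopropylsilyloxy)cyclohex-3-ene-1-carboxylate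
Product: 9 ethyl 8-(2,2-dibromoethenyl)-7-methyl-1,4-dioxaspiro[4.5]decane-7-carboxylate
Conditions: HOCH2CH2OH, TsOH·H2O (cat.), benzene, reflux, Dean–Stark
Reagents that add atoms: ethane-1,2-diol, OCCO
Why: Acid-catalysed protodesilylation and ketalisation should convert the silyl enol ether directly into the C21 dioxolane.

Step 7
Reactants: 9 ethyl 8-(2,2-dibromoethenyl)-7-methyl-1,4-dioxaspiro[4.5]decane-7-carboxylate
Product: 11 ethyl 8-(3-methoxy-3-oxoprop-1-yn-1-yl)-7-methyl-1,4-dioxaspiro[4.5]decane-7-carboxylate, via lithium acetylide 10 (not isolated)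
Conditions: n-BuLi (2.1 equiv), THF, −78 °C; ClCO2Me, −78 → 0 °C
Reagents that add atoms: methyl chloroformate, COC(=O)Cl
Why: Second stage of the Corey–Fuchs sequence (Br/Li exchange, Fritsch–Buttenberg–Wiechell rearrangement, deprotonation), then C-acylation of the acetylide; the hindered, non-enolisable C16 ester should survive at −78 °C.

Step 8
Reactants: 11 ethyl 8-(3-methoxy-3-oxoprop-1-yn-1-yl)-7-methyl-1,4-dioxaspiro[4.5]decane-7-carboxylate
Product: 12 ethyl 8-[(Z)-4-methoxy-4-oxobut-2-en-2-yl]-7-methyl-1,4-dioxaspiro[4.5]decane-7-carboxylate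
Conditions: Me2CuLi, THF, −78 °C; MeOH, −78 °C
Reagents that add atoms: lithium dimethylcuprate, [Li+].C[Cu-]C
Why: syn-Carbocupration of the ynoate (conjugate addition) with cold protonation should put the new methyl cis to H12, hence ring carbon C18 cis to the ester (Z).

Step 9
Reactants: 12 ethyl 8-[(Z)-4-methoxy-4-oxobut-2-en-2-yl]-7-methyl-1,4-dioxaspiro[4.5]decane-7-carboxylate
Product: 13 ethyl 8-[(Z)-4-hydroxybut-2-en-2-yl]-7-methyl-1,4-dioxaspiro[4.5]decane-7-carboxylate
Conditions: i-Bu2AlH (2.1 equiv), CH2Cl2, −78 °C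
Reagents that add atoms: none
Why: Hydride 1,2-reduction of the unhindered conjugated methyl ester should be much faster than attack on the α-quaternary ethyl ester.

Step 10
Reactants: 13 ethyl 8-[(Z)-4-hydroxybut-2-en-2-yl]-7-methyl-1,4-dioxaspiro[4.5]decane-7-carboxylate
Product: 14 ethyl 7-methyl-8-[(Z)-4-(propanoyloxy)but-2-en-2-yl]-1,4-dioxaspiro[4.5]decane-7-carboxylate
Conditions: (EtCO)2O, Et3N, DMAP (cat.), CH2Cl2, 0 °C
Reagents that add atoms: propanoic anhydride, CCC(=O)OC(=O)CC
Why: DMAP-catalysed acylation of the primary allylic alcohol.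

Step 11
Reactants: 14 ethyl 7-methyl-8-[(Z)-4-(propanoyloxy)but-2-en-2-yl]-1,4-dioxaspiro[4.5]decane-7-carboxylate
Product: 17 3-(7-ethoxycarbonyl-7-methyl-1,4-dioxaspiro[4.5]decan-8-yl)-2,3-dimethylpent-4-enoic acid, via silyl ketene acetal 15 (not isolated), via trimethylsilyl ester 16 (not isolated)
Conditions: LiN(i-Pr)2, Me3SiCl–Et3N, THF, −78 °C → reflux; dilute aq. citric acid
Reagents that add atoms: none
Why: Ireland–Claisen [3,3] rearrangement forms C13–C14 and the quaternary C13; the (Z)-CH2O group locks H18 in the alkene plane by allylic 1,3-strain, so C14 should add to the C13 face anti to quaternary C17, which is the target configuration; the C14 epimers are both usable.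

Step 12
Reactants: 17 3-(7-ethoxycarbonyl-7-methyl-1,4-dioxaspiro[4.5]decan-8-yl)-2,3-dimethylpent-4-enoic acid
Product: 18 methyl ester of acid 17
Conditions: MeI, K2CO3, DMF, rt
Reagents that add atoms: iodomethane, CI
Why: SN2 O-alkylation of the carboxylate, which is insensitive to the hindrance at C14.

Step 13
Reactants: 18 methyl ester of acid 17
Product: 19 methyl 3-(7-ethoxycarbonyl-7-methyl-1,4-dioxaspiro[4.5]decan-8-yl)-5-hydroxy-2,3-dimethylpentanoate
Conditions: 9-borabicyclo[3.3.1]nonane, THF, 0 °C → rt; 30% H2O2, aq. NaOAc, 0 °C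
Reagents that add atoms: hydrogen peroxide, OO
Why: Anti-Markovnikov hydroboration–oxidation of the vinyl group gives the C11 alcohol, which is used at once so that it does not lactonise onto C15.

Step 14
Reactants: 19 methyl 3-(7-ethoxycarbonyl-7-methyl-1,4-dioxaspiro[4.5]decan-8-yl)-5-hydroxy-2,3-dimethylpentanoate
Product: 20 methyl 3-(7-ethoxycarbonyl-7-methyl-1,4-dioxaspiro[4.5]decan-8-yl)-2,3-dimethyl-5-oxopentanoate
Conditions: Dess–Martin periodinane, NaHCO3, CH2Cl2, 0 °C
Reagents that add atoms: none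
Why: Dess–Martin oxidation of the primary alcohol to the C11 aldehyde under buffered, non-epimerising conditions.

Step 15
Reactants: 21 pent-3-yn-1-ol
Product: 22 1-methoxy-4-[(pent-3-yn-1-yloxy)methyl]benzene
Conditions: NaH, 4-MeOC6H4CH2Cl, Bu4NI (cat.), THF–DMF, 0 °C → rt
Reagents that add atoms: 4-methoxybenzyl chloride, COc1ccc(CCl)cc1
Why: Williamson etherification protects the future C6 oxygen as a 4-methoxybenzyl ether.

Step 16
Reactants: 22 1-methoxy-4-[(pent-3-yn-1-yloxy)methyl]benzene
Product: 24 1-{[(E)-4-iodopent-3-en-1-yl]oxymethyl}-4-methoxybenzene, via alkenylzirconocene chloride 23 (not isolated)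
Conditions: Cp2Zr(H)Cl (1.5 equiv), THF, 50 °C; I2, 0 °C
Reagents that add atoms: iodine, II
Why: syn-Hydrozirconation, equilibrated with excess hydride so that zirconium sits on the methyl-bearing carbon, then iodinolysis with retention should give the (E)-2-iodoalkene (future C9=C8).

Step 17
Reactants: 24 1-{[(E)-4-iodopent-3-en-1-yl]oxymethyl}-4-methoxybenzene; 20 methyl 3-(7-ethoxycarbonyl-7-methyl-1,4-dioxaspiro[4.5]decan-8-yl)-2,3-dimethyl-5-oxopentanoate
Product: 26 C11 allylic alcohol (both C11 epimers), via alkenyllithium 25 (not isolated)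
Conditions: 24, t-BuLi (2 equiv), Et2O, −78 °C; then 20, −78 °C; aq. NH4Cl at −78 °C
Reagents that add atoms: none
Why: Iodine–lithium exchange with retention of the (E) geometry and 1,2-addition to the aldehyde, which is far more reactive than the two hindered esters; C11 is corrected in steps 18 and 19.

Step 18
Reactants: 26 C11 allylic alcohol (both C11 epimers)
Product: 27 C11 enone
Conditions: Dess–Martin periodinane, NaHCO3, CH2Cl2, 0 °C
Reagents that add atoms: none
Why: Dess–Martin oxidation of the allylic alcohol erases the uncontrolled C11 centre.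

Step 19
Reactants: 27 C11 enone
Product: 29 (11R) δ-lactone with C15 carbonyl and C11 carbinol, via hydroxy ester 28 (not isolated)
Conditions: (S)-1-methyl-3,3-diphenyltetrahydro-1H,3H-pyrrolo[1,2-c][1,3,2]oxazaborole (20 mol %), BH3·SMe2, THF, −30 °C; then pyridinium p-toluenesulfonate (cat.), toluene, 60 °C
Reagents that add atoms: none
Why: Corey–Bakshi–Shibata reduction with the α-methyl alkenyl group as the large substituent should give the (11R) alcohol, and acid-catalysed lactonisation onto the C15 ester then closes the six-membered lactone with the alkenyl group cis to the ring E substituent of C13.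

Step 20
Reactants: 29 (11R) δ-lactone with C15 carbonyl and C11 carbinol
Product: 32 ring C cyclohexene acid (C8, C13, C14 set; C9=C11), via cyclic silyl ketene acetal 30 (not isolated), via trimethylsilyl ester 31 (not isolated)
Conditions: LiN(i-Pr)2, Me3SiCl–Et3N (internal quench), THF, −78 °C → rt; toluene, 110 °C; dilute aq. citric acid
Reagents that add atoms: none
Why: LiN(i-Pr)2 removes the C14 proton and Me3SiCl traps the enolate as the cyclic silyl ketene acetal 30, whose C14=C15–O–C11–C9=C8 array undergoes a thermal [3,3]-sigmatropic shift that forms C8–C14 and breaks C11–O; this is an Ireland–Claisen ring contraction of a 6-alkenyl δ-lactone, known as a route to cyclohexenecarboxylic acids. Ring C (C8, C9, C11, C12, C13, C14) closes by this sigmatropic bond formation through a bicyclo[2.2.2]octane-like array, because the lactone tether allows only a boat transition state, and the alkene emerges at C9=C11. C14 is set by suprafacial delivery of C8 to the lactone face that carries the alkenyl group, which the (11R) carbinol holds cis to the ring E substituent of C13, so the C14 methyl ends cis to C18 and the carboxyl cis to the C13 methyl. C8 is set by the (E) geometry of C9=C8 in the boat, which turns H8 inward so that it ends syn to the C14 methyl, with the C7 chain syn to the carboxyl. The step needs enolisation of C14 next to quaternary C13 and a boat that outruns decomposition of the ketene acetal; the internal silyl quench and the six-membered lactone secure these, while crowding by ring E is the main hazard.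

Step 21
Reactants: 32 ring C cyclohexene acid
Product: 33 C15,C16 diol
Conditions: LiAlH4, THF, reflux
Reagents that add atoms: none
Why: Hydride reduction converts the neopentyl acid (C15) and the ethyl ester (C16) into the two primary alcohols in one operation.

Step 22
Reactants: 33 C15,C16 diol
Product: 34 C15,C16 dialdehyde
Conditions: Dess–Martin periodinane, NaHCO3, CH2Cl2, rt
Reagents that add atoms: none
Why: Dess–Martin oxidation; both aldehydes sit on quaternary carbons and cannot epimerise.

Step 23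
Reactants: 34 C15,C16 dialdehyde
Product: 35 divinyl compound (vinyl groups on C14 and C17)
Conditions: Ph3PCH3Br, KOt-Bu, THF, 0 °C → rt
Reagents that add atoms: methyltriphenylphosphonium bromide, C[P+](c1ccccc1)(c1ccccc1)c1ccccc1.[Br-]
Why: Wittig methylenation of the two non-enolisable aldehydes.

Step 24
Reactants: 35 divinyl compound
Product: 36 tricyclic ring C/D/E diene (C9=C11, C15=C16) with C6 4-methoxybenzyl ether
Conditions: second-generation Grubbs catalyst (5 mol %), toluene, 80 °C
Reagents that add atoms: none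
Why: Ring-closing metathesis of the two vinyl groups closes six-membered ring D (C15=C16) trans-fused on C13–C14; the trisubstituted C9=C11 alkene should stay inert.

Step 25
Reactants: 36 tricyclic diene with C6 4-methoxybenzyl ether
Product: 37 C6 alcohol
Conditions: DDQ, CH2Cl2–pH 7 buffer, 0 °C
Reagents that add atoms: none
Why: Oxidative cleavage of the 4-methoxybenzyl ether leaves the ketal and both alkenes intact.

Step 26
Reactants: 37 C6 alcohol
Product: 38 C6 aldehyde
Conditions: Dess–Martin periodinane, NaHCO3, CH2Cl2, 0 °C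
Reagents that add atoms: none
Why: Dess–Martin oxidation of the primary alcohol.

Step 27
Reactants: 39 2-methoxy-6-methylphenol
Product: 40 4-bromo-2-methoxy-6-methylphenol
Conditions: N-bromosuccinimide, MeCN, 0 °C
Reagents that add atoms: N-bromosuccinimide, BrN1C(=O)CCC1=O
Why: Electrophilic aromatic bromination para to the free hydroxyl (both ortho positions blocked) places bromine on the future C10.

Step 28
Reactants: 40 4-bromo-2-methoxy-6-methylphenol
Product: 41 5-bromo-3-methylbenzene-1,2-diol
Conditions: BBr3, CH2Cl2, −78 → 0 °C; H2O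
Reagents that add atoms: none
Why: Lewis-acid cleavage of the aryl methyl ether.

Step 29
Reactants: 41 5-bromo-3-methylbenzene-1,2-diol
Product: 42 1,2-bis(benzyloxy)-5-bromo-3-methylbenzene
Conditions: PhCH2Br, K2CO3, DMF, 50 °C
Reagents that add atoms: benzyl bromide, BrCc1ccccc1
Why: Double Williamson etherification; the benzyl groups are later removed in the hydrogenation of step 34.

Step 30
Reactants: 42 1,2-bis(benzyloxy)-5-bromo-3-methylbenzene
Product: 43 1,2-bis(benzyloxy)-5-bromo-4-iodo-3-methylbenzene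
Conditions: N-iodosuccinimide, CF3CO2H (cat.), MeCN, rt
Reagents that add atoms: N-iodosuccinimide, IN1C(=O)CCC1=O
Why: Electrophilic iodination should go para to the in-plane C2 benzyloxy group (future C5, between methyl and bromine), since the other free position is shielded by that benzyl group.

Step 31
Reactants: 43 1,2-bis(benzyloxy)-5-bromo-4-iodo-3-methylbenzene; 38 C6 aldehyde
Product: 45 C6 aryl carbinol (both C6 epimers), via aryl Grignard 44 (not isolated)
Conditions: 43, i-PrMgCl·LiCl, THF, −40 °C; then 38, −40 → 0 °C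
Reagents that add atoms: none
Why: Iodine–magnesium exchange is selective for iodide over bromide, the 2-bromoaryl Grignard is stable at this temperature, and its addition to the aldehyde forms C5–C6.

Step 32
Reactants: 45 C6 aryl carbinol
Product: 46 C6 aryl ketone
Conditions: Dess–Martin periodinane, NaHCO3, CH2Cl2, rt
Reagents that add atoms: none
Why: Dess–Martin oxidation of the benzylic alcohol.

Step 33
Reactants: 46 C6 aryl ketone
Product: 47 pentacyclic ketone with C11=C12 and C15=C16
Conditions: Pd(OAc)2 (10 mol %), PPh3 (30 mol %), Et3N, DMF, 90 °C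
Reagents that add atoms: none
Why: Intramolecular Mizoroki–Heck reaction closes ring B by 6-exo-trig carbopalladation of C9=C11; the C7–C6 tether holds the aryl group on the α face of C9 (methyl β, rings B and C cis-fused), and syn β-hydride elimination can only give C11=C12.

Step 34
Reactants: 47 pentacyclic ketone with C11=C12 and C15=C16
Product: 48 saturated catechol with C21 ketal
Conditions: H2 (4 atm), Pd/C, EtOAc–EtOH, rt
Reagents that add atoms: none
Why: Heterogeneous hydrogenation saturates the two disubstituted ring alkenes (no new stereocentre) and hydrogenolyses both benzyl ethers.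

Step 35
Reactants: 48 saturated catechol with C21 ketal
Product: 49 catechol 6,21-diketone
Conditions: 1 M aq. HCl, THF, rt
Reagents that add atoms: water, O
Why: Acid-catalysed ketal hydrolysis frees the C21 ketone before the acid-sensitive guaiane unit is attached.

Step 36
Reactants: 50 (S)-carvone
Product: 51 (2S,5S)-dihydrocarvone
Conditions: Zn dust, KOH, EtOH–H2O, reflux
Reagents that add atoms: none
Why: Zinc conjugate reduction of the enone under equilibrating base should give mainly the 2,5-trans ketone (future G10 and G7).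

Step 37
Reactants: 51 (2S,5S)-dihydrocarvone
Product: 52 ethyl (3S,6S)-3-methyl-2-oxo-6-(prop-1-en-2-yl)cycloheptane-1-carboxylate (C1 epimers)
Conditions: N2CHCO2Et, BF3·OEt2, Et2O, 0 °C
Reagents that add atoms: ethyl diazoacetate, CCOC(=O)C=[N+]=[N-]
Why: Lewis-acid-promoted diazoacetate ring expansion with migration of the less substituted α-carbon inserts the future G5 between the carbonyl (G1) and G6.

Step 38
Reactants: 52 ethyl (3S,6S)-3-methyl-2-oxo-6-(prop-1-en-2-yl)cycloheptane-1-carboxylate
Product: 53 1-(2-oxopropyl) derivative of β-keto ester 52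
Conditions: ClCH2COCH3, K2CO3, NaI (cat.), acetone, reflux
Reagents that add atoms: chloroacetone, CC(=O)CCl
Why: C-Alkylation of the β-keto ester enolate fixes the acetonyl unit (G4, G3, G2) on G5.

Step 39
Reactants: 53 1-(2-oxopropyl) derivative of β-keto ester 52
Product: 54 2-methyl-7-(2-oxopropyl)-5-(prop-1-en-2-yl)cycloheptan-1-one
Conditions: LiCl, DMSO–H2O, 150 °C
Reagents that add atoms: none
Why: Krapcho dealkoxycarbonylation removes the ester under neutral conditions that spare the isopropenyl group.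

Step 40
Reactants: 54 2-methyl-7-(2-oxopropyl)-5-(prop-1-en-2-yl)cycloheptan-1-one
Product: 55 15-nor-guaia-1,11-dien-3-one
Conditions: KOH, EtOH, reflux
Reagents that add atoms: none
Why: Intramolecular aldol condensation of the 1,4-diketone closes the five-membered ring (G2 onto G1); G10 stays in or returns to the favoured arrangement trans to G7.

Step 41
Reactants: 55 15-nor-guaia-1,11-dien-3-one
Product: 56 guaia-1,11-dien-3-one (G4 and G5 epimers)
Conditions: LiN(i-Pr)2, THF, −78 °C; MeI
Reagents that add atoms: iodomethane, CI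
Why: Kinetic α'-enolate formation at G4 and C-methylation install C15; the epimers converge in step 42.

Step 42
Reactants: 56 guaia-1,11-dien-3-one
Product: 58 3-(tert-butyldimethylsilyloxy)guaia-1(5),3,11-triene, via cross-conjugated silyl dienol ether 57 (not isolated)
Conditions: LiN(i-Pr)2, THF, −78 °C; t-BuMe2SiCl, DMPU, −78 °C → rt; then toluene, 60 °C
Reagents that add atoms: tert-butyl(chloro)dimethylsilane, CC(C)(C)[Si](C)(C)Cl
Why: Kinetic O-silylation of the α'-enolate, then thermal [1,5]-hydrogen shifts around the cyclopentadiene, should collect the tautomer with all four substituents on sp2 carbons and G2 as the CH2 group.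

Step 43
Reactants: 49 catechol 6,21-diketone; 58 3-(tert-butyldimethylsilyloxy)guaia-1(5),3,11-triene
Product: 60 dioxane cycloadduct with G3 silyl enol ether, via o-quinone 59 (not isolated)
Conditions: 49, Ag2O, Na2SO4, Et2O, rt, filtration; then 58 (2 equiv), CH2Cl2, −78 → 0 °C
Reagents that add atoms: none
Why: Proposed new method: the o-quinone 59 made by Ag2O acts as an electron-poor O=C–C=O heterodiene toward the distal G1=G5 bond of the 1-silyloxy diene 58; polar, asynchronous bonding of the C3 oxygen (its partner oxygen on C2 becomes a phenoxide stabilised by the para C6 ketone) to the nucleophilic δ-carbon G1 is followed by closure of the C2 oxygen on G5 of the silyloxyallyl cation, both on the diene face anti to the pseudo-axial G10 methyl, which closes the cis-fused dioxane and sets G1 and G5; the closest known reactions are the inverse-electron-demand hetero-Diels–Alder additions of o-quinones to enol ethers and to one double bond of 1,3-dienes and the γ-selective reactions of α-substituted silyl dienol ethers.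

Step 44
Reactants: 60 dioxane cycloadduct with G3 silyl enol ether
Product: 61 G3 enol nonaflate
Conditions: C4F9SO2F, Bu4NF (10 mol %), THF, 0 °C → rt
Reagents that add atoms: nonafluorobutane-1-sulfonyl fluoride, FS(=O)(=O)C(F)(F)C(F)(F)C(F)(F)C(F)(F)F
Why: Fluoride-catalysed conversion of a silyl enol ether into the alkenyl nonaflate is regiospecific and traps the transient enolate before it can exchange protons with the C6 or C21 ketone.

Step 45
Reactants: 61 G3 enol nonaflate
Product: 62 CNP0177131.1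
Conditions: Pd(OAc)2 (5 mol %), PPh3 (10 mol %), HCO2H, Bu3N, DMF, 60 °C
Reagents that add atoms: none
Why: Palladium-catalysed formate reduction of the alkenyl sulfonate replaces the nonaflate by hydrogen and leaves the alkene at G3=G4; ketones, the isopropenyl group and the aryl ethers are expected to be tolerated.

**Compound list**

1 | 2,2-dimethoxyacetaldehyde | COC(OC)C=O | starting material
2 | ethyl 2-(triphenyl-λ5-phosphanylidene)propanoate | CCOC(=O)C(C)=P(c1ccccc1)(c1ccccc1)c1ccccc1 | starting material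
3 | ethyl (E)-4,4-dimethoxy-2-methylbut-2-enoate | CCOC(=O)/C(C)=C/C(OC)OC | intermediate
4 | ethyl (E)-2-methyl-4-oxobut-2-enoate | CCOC(=O)/C(C)=C/C=O | intermediate
5 | but-3-en-2-one | CC(=O)C=C | starting material
6 | 2-(triisopropylsilyloxy)buta-1,3-diene | C=CC(=C)O[Si](C(C)C)(C(C)C)C(C)C | intermediate
7 | ethyl (1S,6S)-6-formyl-1-methyl-3-(triisopropylsilyloxy)cyclohex-3-ene-1-carboxylate (ring E; C1 = C17, C6 = C18; formyl trans to ester) | O=C[C@H]1CC=C(O[Si](C(C)C)(C(C)C)C(C)C)C[C@]1(C)C(=O)OCC | intermediate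
8 | ethyl 6-(2,2-dibromoethenyl)-1-methyl-3-(triisopropylsilyloxy)cyclohex-3-ene-1-carboxylate (ring configuration of 7) | BrC(Br)=C[C@H]1CC=C(O[Si](C(C)C)(C(C)C)C(C)C)C[C@]1(C)C(=O)OCC | intermediate
9 | ethyl 8-(2,2-dibromoethenyl)-7-methyl-1,4-dioxaspiro[4.5]decane-7-carboxylate (C8 side chain cis to C7 methyl) | BrC(Br)=C[C@H]1CCC2(OCCO2)C[C@]1(C)C(=O)OCC | intermediate
10 | lithium acetylide from 9 (8-(lithioethynyl) compound) | [Li]C#C[C@H]1CCC2(OCCO2)C[C@]1(C)C(=O)OCC | intermediate
11 | ethyl 8-(3-methoxy-3-oxoprop-1-yn-1-yl)-7-methyl-1,4-dioxaspiro[4.5]decane-7-carboxylate | COC(=O)C#C[C@H]1CCC2(OCCO2)C[C@]1(C)C(=O)OCC | intermediate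
12 | ethyl 8-[(Z)-4-methoxy-4-oxobut-2-en-2-yl]-7-methyl-1,4-dioxaspiro[4.5]decane-7-carboxylate | COC(=O)/C=C(/C)[C@H]1CCC2(OCCO2)C[C@]1(C)C(=O)OCC | intermediate
13 | ethyl 8-[(Z)-4-hydroxybut-2-en-2-yl]-7-methyl-1,4-dioxaspiro[4.5]decane-7-carboxylate | OC/C=C(/C)[C@H]1CCC2(OCCO2)C[C@]1(C)C(=O)OCC | intermediate
14 | ethyl 7-methyl-8-[(Z)-4-(propanoyloxy)but-2-en-2-yl]-1,4-dioxaspiro[4.5]decane-7-carboxylate | CCC(=O)OC/C=C(/C)[C@H]1CCC2(OCCO2)C[C@]1(C)C(=O)OCC | intermediate
15 | trimethylsilyl ketene acetal of propanoate 14 | CC=C(O[Si](C)(C)C)OC/C=C(/C)[C@H]1CCC2(OCCO2)C[C@]1(C)C(=O)OCC | intermediate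
16 | trimethylsilyl ester of acid 17 | C[Si](C)(C)OC(=O)C(C)[C@@](C)(C=C)[C@H]1CCC2(OCCO2)C[C@]1(C)C(=O)OCC | intermediate
17 | 3-(7-ethoxycarbonyl-7-methyl-1,4-dioxaspiro[4.5]decan-8-yl)-2,3-dimethylpent-4-enoic acid (C13 as in the target, C14 epimers) | OC(=O)C(C)[C@@](C)(C=C)[C@H]1CCC2(OCCO2)C[C@]1(C)C(=O)OCC | intermediate
18 | methyl ester of acid 17 | COC(=O)C(C)[C@@](C)(C=C)[C@H]1CCC2(OCCO2)C[C@]1(C)C(=O)OCC | intermediate
19 | methyl 3-(7-ethoxycarbonyl-7-methyl-1,4-dioxaspiro[4.5]decan-8-yl)-5-hydroxy-2,3-dimethylpentanoate | COC(=O)C(C)[C@@](C)(CCO)[C@H]1CCC2(OCCO2)C[C@]1(C)C(=O)OCC | intermediate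
20 | methyl 3-(7-ethoxycarbonyl-7-methyl-1,4-dioxaspiro[4.5]decan-8-yl)-2,3-dimethyl-5-oxopentanoate (C11 aldehyde) | COC(=O)C(C)[C@@](C)(CC=O)[C@H]1CCC2(OCCO2)C[C@]1(C)C(=O)OCC | intermediate
21 | pent-3-yn-1-ol | CC#CCCO | starting material
22 | 1-methoxy-4-[(pent-3-yn-1-yloxy)methyl]benzene | CC#CCCOCc1ccc(OC)cc1 | intermediate
23 | chlorobis(cyclopentadienyl)[(E)-5-(4-methoxybenzyloxy)pent-2-en-2-yl]zirconium | Cl[Zr](C1C=CC=C1)(C1C=CC=C1)/C(C)=C/CCOCc1ccc(OC)cc1 | intermediate
24 | 1-{[(E)-4-iodopent-3-en-1-yl]oxymethyl}-4-methoxybenzene | I/C(C)=C/CCOCc1ccc(OC)cc1 | intermediate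
25 | [(Z)-5-(4-methoxybenzyloxy)pent-2-en-2-yl]lithium | [Li]/C(C)=C/CCOCc1ccc(OC)cc1 | intermediate
26 | C11 allylic alcohol: methyl ester 20 carrying the (E)-alkenyl group on C11 (C11 and C14 epimers) | COC(=O)C(C)[C@@](C)(CC(O)/C(C)=C/CCOCc1ccc(OC)cc1)[C@H]1CCC2(OCCO2)C[C@]1(C)C(=O)OCC | intermediate
27 | C11 enone | COC(=O)C(C)[C@@](C)(CC(=O)/C(C)=C/CCOCc1ccc(OC)cc1)[C@H]1CCC2(OCCO2)C[C@]1(C)C(=O)OCC | intermediate
28 | (11R) hydroxy ester | COC(=O)C(C)[C@@](C)(C[C@@H](O)/C(C)=C/CCOCc1ccc(OC)cc1)[C@H]1CCC2(OCCO2)C[C@]1(C)C(=O)OCC | intermediate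
29 | (11R) δ-lactone (C15 carbonyl, C11 carbinol with (E)-alkenyl chain cis to the ring E substituent of C13; C14 epimers), key-step precursor | O=C1O[C@@H](/C(C)=C/CCOCc2ccc(OC)cc2)C[C@@](C)([C@H]2CCC3(OCCO3)C[C@]2(C)C(=O)OCC)C1C | intermediate
30 | cyclic trimethylsilyl ketene acetal of lactone 29 | CC1=C(O[Si](C)(C)C)O[C@@H](/C(C)=C/CCOCc2ccc(OC)cc2)C[C@@]1(C)[C@H]1CCC2(OCCO2)C[C@]1(C)C(=O)OCC | intermediate
31 | trimethylsilyl ester of acid 32 | COc1ccc(COCC[C@@H]2C(C)=CC[C@@](C)([C@H]3CCC4(OCCO4)C[C@]3(C)C(=O)OCC)[C@]2(C)C(=O)O[Si](C)(C)C)cc1 | intermediate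
32 | ring C cyclohexene acid (C9=C11; C8 H syn to the C14 methyl; C15 carboxyl on C14), key-step product | COc1ccc(COCC[C@@H]2C(C)=CC[C@@](C)([C@H]3CCC4(OCCO4)C[C@]3(C)C(=O)OCC)[C@]2(C)C(=O)O)cc1 | intermediate
33 | C15,C16 diol | COc1ccc(COCC[C@@H]2C(C)=CC[C@@](C)([C@H]3CCC4(OCCO4)C[C@]3(C)CO)[C@]2(C)CO)cc1 | intermediate
34 | C15,C16 dialdehyde | COc1ccc(COCC[C@@H]2C(C)=CC[C@@](C)([C@H]3CCC4(OCCO4)C[C@]3(C)C=O)[C@]2(C)C=O)cc1 | intermediate
35 | divinyl compound (vinyl groups on C14 and C17) | COc1ccc(COCC[C@@H]2C(C)=CC[C@@](C)([C@H]3CCC4(OCCO4)C[C@]3(C)C=C)[C@]2(C)C=C)cc1 | intermediate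
36 | tricyclic ring C/D/E diene (C9=C11, C15=C16; C/D trans, D/E trans) with C6 4-methoxybenzyl ether | COc1ccc(COCC[C@@H]2C(C)=CC[C@@]3(C)[C@H]4CCC5(OCCO5)C[C@]4(C)C=C[C@]23C)cc1 | intermediate
37 | tricyclic C6 alcohol | OCC[C@@H]1C(C)=CC[C@@]2(C)[C@H]3CCC4(OCCO4)C[C@]3(C)C=C[C@]12C | intermediate
38 | tricyclic C6 aldehyde | O=CC[C@@H]1C(C)=CC[C@@]2(C)[C@H]3CCC4(OCCO4)C[C@]3(C)C=C[C@]12C | intermediate
39 | 2-methoxy-6-methylphenol | COc1cccc(C)c1O | starting material
40 | 4-bromo-2-methoxy-6-methylphenol | COc1cc(Br)cc(C)c1O | intermediate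
41 | 5-bromo-3-methylbenzene-1,2-diol | Cc1cc(Br)cc(O)c1O | intermediate
42 | 1,2-bis(benzyloxy)-5-bromo-3-methylbenzene | Cc1cc(Br)cc(OCc2ccccc2)c1OCc1ccccc1 | intermediate
43 | 1,2-bis(benzyloxy)-5-bromo-4-iodo-3-methylbenzene | Cc1c(I)c(Br)cc(OCc2ccccc2)c1OCc1ccccc1 | intermediate
44 | [3,4-bis(benzyloxy)-6-bromo-2-methylphenyl]magnesium chloride | Cc1c([Mg]Cl)c(Br)cc(OCc2ccccc2)c1OCc1ccccc1 | intermediate
45 | C6 aryl carbinol (C6 epimers) | OC(C[C@@H]1C(C)=CC[C@@]2(C)[C@H]3CCC4(OCCO4)C[C@]3(C)C=C[C@]12C)c1c(C)c(OCc2ccccc2)c(OCc2ccccc2)cc1Br | intermediate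
46 | C6 aryl ketone | O=C(C[C@@H]1C(C)=CC[C@@]2(C)[C@H]3CCC4(OCCO4)C[C@]3(C)C=C[C@]12C)c1c(C)c(OCc2ccccc2)c(OCc2ccccc2)cc1Br | intermediate
47 | pentacyclic 2,3-bis(benzyloxy) 6-ketone with C11=C12 and C15=C16, C21 ketal (8β-H, 9β-methyl) | Cc1c2C(=O)C[C@@H]3[C@@](C)(C=C[C@@]4(C)[C@H]5CCC6(OCCO6)C[C@]5(C)C=C[C@]34C)c2cc(OCc2ccccc2)c1OCc1ccccc1 | intermediate
48 | saturated pentacyclic catechol 6-ketone with C21 ketal | Cc1c2C(=O)C[C@@H]3[C@@](C)(CC[C@@]4(C)[C@H]5CCC6(OCCO6)C[C@]5(C)CC[C@]34C)c2cc(O)c1O | intermediate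
49 | pentacyclic catechol 6,21-diketone (2,3-dihydroxy A-ring aromatic triterpenoid part of the target) | Cc1c2C(=O)C[C@@H]3[C@@](C)(CC[C@@]4(C)[C@H]5CCC(=O)C[C@]5(C)CC[C@]34C)c2cc(O)c1O | intermediate
50 | (S)-carvone | O=C1C(C)=CC[C@H](C(C)=C)C1 | starting material
51 | (2S,5S)-dihydrocarvone (2,5-trans) | O=C1[C@@H](C)CC[C@H](C(C)=C)C1 | intermediate
52 | ethyl (3S,6S)-3-methyl-2-oxo-6-(prop-1-en-2-yl)cycloheptane-1-carboxylate (C1 epimers) | O=C1[C@@H](C)CC[C@H](C(C)=C)CC1C(=O)OCC | intermediate
53 | ethyl 3-methyl-2-oxo-1-(2-oxopropyl)-6-(prop-1-en-2-yl)cycloheptane-1-carboxylate (C3, C6 as in 52) | O=C1[C@@H](C)CC[C@H](C(C)=C)CC1(CC(C)=O)C(=O)OCC | intermediate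
54 | 2-methyl-7-(2-oxopropyl)-5-(prop-1-en-2-yl)cycloheptan-1-one (G10, G7 as in 51; G5 epimers) | O=C1[C@@H](C)CC[C@H](C(C)=C)CC1CC(C)=O | intermediate
55 | 15-nor-guaia-1,11-dien-3-one (G5 epimers) | O=C1C=C2[C@@H](C)CC[C@H](C(C)=C)CC2C1 | intermediate
56 | guaia-1,11-dien-3-one (G4 and G5 epimers) | O=C1C=C2[C@@H](C)CC[C@H](C(C)=C)CC2C1C | intermediate
57 | 3-(tert-butyldimethylsilyloxy)guaia-1,3,11-triene (cross-conjugated, G5–H) | CC1=C(O[Si](C)(C)C(C)(C)C)C=C2[C@@H](C)CC[C@H](C(C)=C)CC12 | intermediate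
58 | 3-(tert-butyldimethylsilyloxy)guaia-1(5),3,11-triene (G10 methyl trans to G7 isopropenyl) | CC1=C(O[Si](C)(C)C(C)(C)C)CC2=C1C[C@@H](C(C)=C)CC[C@@H]2C | intermediate
59 | ring A o-quinone (2,3-dione) of diketone 49 | CC1=C2C(=O)C[C@@H]3[C@@](C)(CC[C@@]4(C)[C@H]5CCC(=O)C[C@]5(C)CC[C@]34C)C2=CC(=O)C1=O | intermediate
60 | dioxane cycloadduct (C3–O–G1, C2–O–G5, cis, anti to the G10 methyl) with G3 tert-butyldimethylsilyl enol ether | C=C(C)[C@H]1CC[C@H](C)[C@]23CC(O[Si](C)(C)C(C)(C)C)=C(C)[C@@]2(C1)Oc1cc2c(c(C)c1O3)C(=O)C[C@@H]1[C@@]2(C)CC[C@@]2(C)[C@H]3CCC(=O)C[C@]3(C)CC[C@]12C | intermediate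
61 | G3 enol nonafluorobutanesulfonate of the cycloadduct | C=C(C)[C@H]1CC[C@H](C)[C@]23CC(OS(=O)(=O)C(F)(F)C(F)(F)C(F)(F)C(F)(F)F)=C(C)[C@@]2(C1)Oc1cc2c(c(C)c1O3)C(=O)C[C@@H]1[C@@]2(C)CC[C@@]2(C)[C@H]3CCC(=O)C[C@]3(C)CC[C@]12C | intermediate
62 | CNP0177131.1 | C=C(C)[C@H]1CC[C@H](C)[C@]23CC=C(C)[C@@]2(C1)Oc1cc2c(c(C)c1O3)C(=O)C[C@@H]1[C@@]2(C)CC[C@@]2(C)[C@H]3CCC(=O)C[C@]3(C)CC[C@]12C | target

**Step count and risks**

Total step count: 45. Longest linear sequence: 31 steps (steps 1, 2, 4–14, 17–26, 31–35, 43–45).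

Steps most likely to fail:

1. Step 43 (new method). The quinone may instead add across the enol ether bond G3=G4 or bond through the other oxygen first, face selection at G1/G5 may be poor, or the diene tautomer may drift before it reacts. Fallback with known chemistry, setting out from enone 56 and coming back at target 62: reduction of 56 with NaBH4/CeCl3·7H2O to guaia-1,11-dien-3-ol F1, dehydration with methyl N-(triethylammoniosulfonyl)carbamate and thermal equilibration to guaia-1(5),3,11-triene F2, then direct [4+2] addition of o-quinone 59 (from 49 and Ag2O) to F2, the known o-quinone/1,3-diene cycloaddition. This drops the oxygen handle and steps 44 and 45, at the price of site and regioisomers that would have to be separated.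

2. Step 20. Enolisation of C14 beside quaternary C13 may be incomplete, or the crowded boat may be reached so slowly that the silyl ketene acetal decomposes instead of rearranging. Fallback setting out from enone 27 and coming back at diol 33: base-mediated intramolecular Michael addition (Cs2CO3, MeCN) of the C14 ester enolate to C8 of the enone gives ring C ketone F3 (the diastereomer with H8 syn to the C14 methyl is separated). Thermodynamic enol triflate formation (Tf2O, 2,6-di-tert-butyl-4-methylpyridine) toward C9 gives C9=C11 enol triflate F4, and reduction with Pd(OAc)2, PPh3, HCO2H and Bu3N gives cyclohexene diester F5, which LiAlH4 reduces to 33.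

3. Step 11. The hindered (Z)-allyl ester may rearrange sluggishly (enolate loss through ketene formation), or face selection at C13 may be incomplete. Fallback setting out from (Z)-enoate 12 and coming back at lactone 29: conjugate addition of lithium di(prop-1-en-2-yl)cuprate with Me3SiCl, anti to C17 in the same locked conformer, gives pentenoate F6. Hydroboration–oxidation of the isopropenyl group with spontaneous lactonisation gives δ-lactone F7 (C11 carbonyl, O–C15). Single addition of alkenyllithium 25 at −78 °C gives hydroxy enone F8, CBS reduction as in step 19 gives (11R) diol F9, and oxidative lactonisation of the 1,5-diol with TEMPO and PhI(OAc)2 gives 29.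

**Further compounds**

F1 | step 43 | guaia-1,11-dien-3-ol (C3, C4, C5 epimers) | OC1C=C2[C@@H](C)CC[C@H](C(C)=C)CC2C1C
F2 | step 43 | guaia-1(5),3,11-triene | CC1=CCC2=C1C[C@@H](C(C)=C)CC[C@@H]2C
F3 | step 20 | ring C 11-ketone from Michael closure (C8–C14 bond; C9 epimers) | COc1ccc(COCC[C@@H]2C(C)C(=O)C[C@@](C)([C@H]3CCC4(OCCO4)C[C@]3(C)C(=O)OCC)[C@]2(C)C(=O)OC)cc1
F4 | step 20 | C9=C11 enol triflate of ketone F3 | COc1ccc(COCC[C@@H]2C(C)=C(OS(=O)(=O)C(F)(F)F)C[C@@](C)([C@H]3CCC4(OCCO4)C[C@]3(C)C(=O)OCC)[C@]2(C)C(=O)OC)cc1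
F5 | step 20 | methyl ester of acid 32 | COc1ccc(COCC[C@@H]2C(C)=CC[C@@](C)([C@H]3CCC4(OCCO4)C[C@]3(C)C(=O)OCC)[C@]2(C)C(=O)OC)cc1
F6 | step 11 | methyl 3-(7-ethoxycarbonyl-7-methyl-1,4-dioxaspiro[4.5]decan-8-yl)-3,4-dimethylpent-4-enoate | COC(=O)C[C@](C)(C(C)=C)[C@H]1CCC2(OCCO2)C[C@]1(C)C(=O)OCC
F7 | step 11 | δ-lactone with C11 carbonyl and O–C15 (C14 epimers) | O=C1C[C@@](C)([C@H]2CCC3(OCCO3)C[C@]2(C)C(=O)OCC)C(C)CO1
F8 | step 11 | C15 hydroxy C11 enone | OCC(C)[C@@](C)(CC(=O)/C(C)=C/CCOCc1ccc(OC)cc1)[C@H]1CCC2(OCCO2)C[C@]1(C)C(=O)OCC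
F9 | step 11 | (11R) C11,C15 diol | OCC(C)[C@@](C)(C[C@@H](O)/C(C)=C/CCOCc1ccc(OC)cc1)[C@H]1CCC2(OCCO2)C[C@]1(C)C(=O)OCC
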